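## Analysis of the target

Target 16 is an open-chain bis(bibenzyl) with four benzene rings in a row, joined as A–CH2CH2–B–O–C–CH2CH2–D. Ring A is a 3-hydroxyphenyl group, ring B a 1,4-phenylene, ring C a 1,2,4-trisubstituted ring with a free hydroxyl ortho to the ether oxygen, and ring D a 3-substituted catechol. The molecule has no stereocentre and no alkene geometry, so any stereocentre made on the way has to be erased. The four phenols are the sensitive groups: the ring D catechol oxidises easily to the ortho-quinone, and ring C is a second electron-rich 2-aryloxyphenol. They must stay masked until the end and be unmasked without cleaving the diaryl ether. The difficulty is the unsymmetrical order of the pieces: two different two-carbon bridges and one diaryl ether must be made with the ring C pattern fixed (ether oxygen meta and hydroxyl para to the bridge). The strategy rests on the bridge between C1 of ring A and C4 of ring B. Its two sp3 carbons each carry one aryl group, which is what a vinyl group becomes when one carbon takes up an aryl nucleophile and the other an aryl electrophile. The boron that comes with this joining ends on a benzylic carbon, where it can be exchanged for hydrogen.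

## Retrosynthetic reasoning

Target 16 is traced back to its tetramethyl ether 15 by cutting the four O–CH3 bonds. Methyl ethers are chosen because they survive an aryllithium, a palladium catalyst, fluoride and hydrogenation, and because one Lewis-acid treatment removes all four while leaving the diaryl ether intact. Unmasking comes last so that the catechol is never carried through a metal-mediated step.

Tetramethyl ether 15 is traced back to the racemic benzylic boronate 14 by replacing one benzylic C–H of the A–B bridge with a C–B bond. The forward step is a protodeboronation, feasible because the carbon bears ring B and can carry negative charge once boron is made four-coordinate by fluoride. This removes the only stereocentre of the route.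

Boronate 14 is cut at two bonds at once: the bond from C4 of ring B to the boron-bearing carbon, and the bond from the CH2 to C1 of ring A. This gives aryl bromide 8, vinylboronic ester 11 and triflate 10. The cut is made here and not at the C–D bridge because ring B gets its bromine at no extra cost from the partner used to make the ether, and ring A needs only a sulfonate on a phenol that can be bought. The advanced fragment needs neither an aldehyde nor a phosphonium group. In the forward direction, 8 becomes aryllithium 12, which adds to 11 to give the boronate complex 13. Palladium must then induce migration of the ring B aryl from boron to carbon rather than transfer it directly to the metal.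

Triflate 10 comes from 3-methoxyphenol 9 by sulfonylation of the hydroxyl.

Aryl bromide 8 is cut at the O–C bond between the ether oxygen and ring B, giving phenol 6 and 4-bromophenylboronic acid 7. An oxidative copper coupling with a boronic acid is chosen over a copper- or palladium-mediated coupling with an aryl halide because it runs at room temperature and does not touch the C–Br bond needed later.

Phenol 6 is traced back to stilbene 5, in which the C–D bridge is an alkene and the phenol is a benzyl ether, so that one hydrogenation does both jobs. Stilbene 5 is cut at the double bond into aldehyde 3 and ylide 4. Ylide 4 comes from phosphonium salt 2, which is made from benzyl alcohol 1. Rings C and D are thus bought with their oxygens in place, and the alkene geometry does not matter.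

## Alternatives that were turned down

Alternative 1: Ring D is not bought but made, by cutting its C1–C6 bond.
- Key step: Aqueous acid would unmask the ketal-protected 2-acyl-2,5-dimethoxytetrahydrofuran A2 to the 4,5-dioxo aldehyde A3. The CH2 beside the diketone of A3 would then add to the aldehyde, and loss of water and enolisation would give A1, the di-O-methyl target with the catechol free.
- In its favour: The 1,2,3-pattern of ring D is fixed by the chain, and the catechol is freed under mild acid rather than by a boron halide. On this point it is stronger than the chosen route.
- Against: A2 has to come from the 2-acylfuran A4, which already contains rings A, B and C, both the A–B bridge and the ether. The oxidative methoxylation of the furan in A4 would compete with oxidation or halogenation of three electron-rich arenes. A3 has several enolisable positions and can condense in other ways or oligomerise. A1 still carries two methyl ethers, so a demethylation is needed anyway, now on a molecule with a free catechol.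
- Comparison: Many steps are spent building an arene that can be bought as 1. The chosen route offers convergence and a short approach to the key step in place of the milder catechol release.

Alternative 2: Ring C is made by a three-plus-three annulation that forms its C1–C6 and C3–C4 bonds.
- Key step: The aryloxyacetone A6 and the 2-substituted vinamidinium salt A7 would condense under a strong alkoxide base with loss of two molecules of dimethylamine, giving A5, the tri-O-methyl target with the ring C hydroxyl free.
- In its favour: The ortho-aryloxyphenol is formed with unambiguous regiochemistry, and the ether oxygen is attached by a simple O-alkylation instead of a copper-mediated arylation. On these two points it is as strong as or stronger than step 4.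
- Against: A7 needs a Vilsmeier-type double formylation next to an electron-rich dimethoxyphenyl ring, which can itself be formylated or acylated. The second ring-forming bond must come from the unactivated methyl group of A6, so the open dienaminone may stall or the ketone may self-condense. The A–B bibenzyl in A6 still needs its own olefination and reduction, so no steps are saved, and three methyl ethers remain to be cleaved.
- Comparison: The chosen route puts its risk into a catalytic coupling with close precedent on aryl migrating groups and aryl triflates. It makes ring C from a benzaldehyde, 3, that is bought with the right pattern.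

Alternative 3: Ring D is cut at its C1–CH2 bond and its C2–O bond.
- Key step: The Grignard reagent A9, which holds rings A, B and C, would add to 3-methoxybenzyne A11, made from 3-fluoroanisole A10 by ortho-lithiation and loss of fluoride. The resulting arylmagnesium would be trapped with a borate ester and oxidised to give A8.
- In its favour: One pot forms a C–C and a C–O bond. The methoxy group directs the nucleophile to the distal aryne carbon, so regiocontrol is as secure as in the chosen route, and no palladium is needed.
- Against: The most advanced fragment is used as the stoichiometric nucleophile against a short-lived aryne that also reacts with its own lithiated precursor. A9 requires a two-carbon chain with a terminal carbon–magnesium bond on ring C, which adds steps and invites elimination to a styrene. The arylmagnesium to be borylated is flanked by two ortho substituents. The two catechol oxygens are differentiated, which is of no use here.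
- Comparison: The chosen route also joins three components through an organometallic. It generates the advanced nucleophile cleanly by halogen–lithium exchange, uses cheap partners, and buys ring D complete.

Key step: step 6

Remark on the chemistry: 3-benzyloxy-4-methoxybenzaldehyde (O-benzylisovanillin) is taken as a purchasable starting material, and an achiral ligand is used in the key step so that boronate 14 forms as a racemate.

## Route

Step 1
Reactants: 1 2,3-dimethoxybenzyl alcohol
Product: 2 (2,3-dimethoxybenzyl)triphenylphosphonium bromide
Conditions: PPh3·HBr, MeCN, reflux
Reagents that add atoms: triphenylphosphine hydrobromide, Br.c1ccc(cc1)P(c1ccccc1)c1ccccc1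
Why: The electron-rich benzylic alcohol is protonated and displaced, and triphenylphosphine captures the benzylic electrophile to give the phosphonium salt directly (phosphonium salt formation from a benzyl alcohol); the salt should crystallise from the reaction mixture.

Step 2
Reactants: 2 (2,3-dimethoxybenzyl)triphenylphosphonium bromide; 3 3-benzyloxy-4-methoxybenzaldehyde
Product: 5 2-benzyloxy-4-[2-(2,3-dimethoxyphenyl)ethenyl]-1-methoxybenzene (E/Z mixture), via phosphonium ylide 4 (not isolated)
Conditions: KOtBu, THF, 0 °C; then 3, 0 °C to rt
Reagents that add atoms: none
Why: Wittig olefination of an aromatic aldehyde with a semi-stabilised benzylic ylide; it should give a mixture of alkene isomers, which is acceptable because the double bond is hydrogenated in the next step.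

Step 3
Reactants: 5 2-benzyloxy-4-[2-(2,3-dimethoxyphenyl)ethenyl]-1-methoxybenzene (E/Z mixture)
Product: 6 5-[2-(2,3-dimethoxyphenyl)ethyl]-2-methoxyphenol
Conditions: H2 (1 atm), Pd/C (10%), EtOAc–EtOH, rt
Reagents that add atoms: none
Why: Catalytic hydrogenation saturates the stilbene double bond and cleaves the benzyl ether by hydrogenolysis in the same operation; the aryl methyl ethers are inert.

Step 4
Reactants: 6 5-[2-(2,3-dimethoxyphenyl)ethyl]-2-methoxyphenol; 7 4-bromophenylboronic acid
Product: 8 2-(4-bromophenoxy)-4-[2-(2,3-dimethoxyphenyl)ethyl]-1-methoxybenzene
Conditions: Cu(OAc)2 (1 equiv), pyridine, 4 Å MS, CH2Cl2, dry air, rt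
Reagents that add atoms: none
Why: Chan–Lam oxidative coupling of a phenol with an arylboronic acid forms the diaryl ether at room temperature and leaves the C–Br bond untouched, since divalent copper does not insert into aryl bromides under these conditions. Air returns the copper to divalent copper, so the salt is not consumed in the net equation.

Step 5
Reactants: 9 3-methoxyphenol
Product: 10 3-methoxyphenyl trifluoromethanesulfonate
Conditions: Tf2O, pyridine, CH2Cl2, 0 °C
Reagents that add atoms: trifluoromethanesulfonic anhydride, O=S(=O)(OS(=O)(=O)C(F)(F)F)C(F)(F)F
Why: O-Sulfonylation of a phenol with triflic anhydride and an amine base is a standard way to an aryl triflate.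

Step 6
Reactants: 8 2-(4-bromophenoxy)-4-[2-(2,3-dimethoxyphenyl)ethyl]-1-methoxybenzene; 11 vinylboronic acid pinacol ester; 10 3-methoxyphenyl trifluoromethanesulfonate
Product: 14 racemic 2-[1-{4-[5-(2-(2,3-dimethoxyphenyl)ethyl)-2-methoxyphenoxy]phenyl}-2-(3-methoxyphenyl)ethyl]-4,4,5,5-tetramethyl-1,3,2-dioxaborolane, via aryllithium 12 (not isolated), via lithium vinylboronate complex 13 (not isolated)
Conditions: t-BuLi (2 equiv), THF, −78 °C; 11, −78 °C to rt; then Pd(OAc)2 (cat.), 1,1'-bis(dicyclohexylphosphino)ferrocene (cat.), 10, NaOTf, THF, 60 °C
Reagents that add atoms: none
Why: Bromine–lithium exchange on 8 (the second equivalent of t-BuLi destroys the tert-butyl bromide formed) gives aryllithium 12, which adds to the empty orbital on boron of 11 to give the four-coordinate boronate 13. Triflate 10 adds oxidatively to the zerovalent palladium formed from Pd(OAc)2 and the bisphosphine; because triflate is a poor ligand, the resulting divalent arylpalladium is cationic and takes up the alkene of 13 as a π-ligand. This activation triggers a 1,2-metallate shift: the ring B aryl moves from boron to the α-carbon while palladium bonds to the β-carbon, and reductive elimination then joins that CH2 to C1 of ring A and regenerates zerovalent palladium. The closest known reaction type is the palladium-catalysed conjunctive cross-coupling of vinylboron ate complexes with aryl triflates. No ring is closed. The one new stereocentre, the boron-bearing benzylic carbon, is formed without control because the ligand is achiral, so 14 should be racemic; this is harmless because the centre becomes a CH2 group in step 7. The step needs the metallate shift to win over direct transfer of aryl or vinyl from boron to palladium and over β-hydride elimination from the alkylpalladium. The non-coordinating triflate, the wide-bite-angle ferrocenyl bisphosphine and the removal of bromide as NaBr by NaOTf favour the shift, and fast reductive elimination from the chelated complex suppresses β-hydride elimination. The methyl ethers and the diaryl ether are inert to the aryllithium at −78 °C and to the catalyst.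

Step 7
Reactants: 14 racemic 2-[1-{4-[5-(2-(2,3-dimethoxyphenyl)ethyl)-2-methoxyphenoxy]phenyl}-2-(3-methoxyphenyl)ethyl]-4,4,5,5-tetramethyl-1,3,2-dioxaborolane
Product: 15 4-[2-(2,3-dimethoxyphenyl)ethyl]-1-methoxy-2-{4-[2-(3-methoxyphenyl)ethyl]phenoxy}benzene
Conditions: TBAF·3H2O, toluene, 80 °C
Reagents that add atoms: none
Why: Fluoride-mediated protodeboronation of a benzylic boronic ester: fluoride makes boron four-coordinate, the C–B bond breaks with negative charge developing on the carbon stabilised by ring B, and the water of hydration delivers the proton. The stereocentre is erased.

Step 8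
Reactants: 15 4-[2-(2,3-dimethoxyphenyl)ethyl]-1-methoxy-2-{4-[2-(3-methoxyphenyl)ethyl]phenoxy}benzene
Product: 16 3-[2-(4-hydroxy-3-{4-[2-(3-hydroxyphenyl)ethyl]phenoxy}phenyl)ethyl]benzene-1,2-diol (the target)
Conditions: BBr3, CH2Cl2, −78 °C to rt; then H2O
Reagents that add atoms: none
Why: Lewis-acid demethylation of aryl methyl ethers: boron coordinates each ether oxygen and bromide attacks the methyl group, and aqueous work-up hydrolyses the aryl borates to the four phenols. The diaryl ether has no alkyl carbon for bromide to attack and should survive.

## Compound list

1 | 2,3-dimethoxybenzyl alcohol | COc1cccc(CO)c1OC | starting material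
2 | (2,3-dimethoxybenzyl)triphenylphosphonium bromide | COc1cccc(C[P+](c2ccccc2)(c2ccccc2)c2ccccc2)c1OC.[Br-] | intermediate
3 | 3-benzyloxy-4-methoxybenzaldehyde | COc1ccc(C=O)cc1OCc1ccccc1 | starting material
4 | (2,3-dimethoxybenzylidene)triphenylphosphorane (ylide, not isolated) | COc1cccc(C=P(c2ccccc2)(c2ccccc2)c2ccccc2)c1OC | intermediate
5 | 2-benzyloxy-4-[2-(2,3-dimethoxyphenyl)ethenyl]-1-methoxybenzene (E/Z mixture) | COc1ccc(C=Cc2cccc(OC)c2OC)cc1OCc1ccccc1 | intermediate
6 | 5-[2-(2,3-dimethoxyphenyl)ethyl]-2-methoxyphenol | COc1ccc(CCc2cccc(OC)c2OC)cc1O | intermediate
7 | 4-bromophenylboronic acid | OB(O)c1ccc(Br)cc1 | starting material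
8 | 2-(4-bromophenoxy)-4-[2-(2,3-dimethoxyphenyl)ethyl]-1-methoxybenzene | COc1ccc(CCc2cccc(OC)c2OC)cc1Oc1ccc(Br)cc1 | intermediate
9 | 3-methoxyphenol | COc1cccc(O)c1 | starting material
10 | 3-methoxyphenyl trifluoromethanesulfonate | COc1cccc(OS(=O)(=O)C(F)(F)F)c1 | intermediate
11 | vinylboronic acid pinacol ester | C=CB1OC(C)(C)C(C)(C)O1 | starting material
12 | {4-[5-(2-(2,3-dimethoxyphenyl)ethyl)-2-methoxyphenoxy]phenyl}lithium (not isolated) | COc1ccc(CCc2cccc(OC)c2OC)cc1Oc1ccc([Li])cc1 | intermediate
13 | lithium aryl(vinyl)pinacolatoborate from 12 and 11 (not isolated) | [Li+].C=C[B-]1(c2ccc(Oc3cc(CCc4cccc(OC)c4OC)ccc3OC)cc2)OC(C)(C)C(C)(C)O1 | intermediate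
14 | racemic 2-[1-{4-[5-(2-(2,3-dimethoxyphenyl)ethyl)-2-methoxyphenoxy]phenyl}-2-(3-methoxyphenyl)ethyl]-4,4,5,5-tetramethyl-1,3,2-dioxaborolane | COc1cccc(CC(B2OC(C)(C)C(C)(C)O2)c2ccc(Oc3cc(CCc4cccc(OC)c4OC)ccc3OC)cc2)c1 | intermediate
15 | 4-[2-(2,3-dimethoxyphenyl)ethyl]-1-methoxy-2-{4-[2-(3-methoxyphenyl)ethyl]phenoxy}benzene | COc1cccc(CCc2ccc(Oc3cc(CCc4cccc(OC)c4OC)ccc3OC)cc2)c1 | intermediate
16 | 3-[2-(4-hydroxy-3-{4-[2-(3-hydroxyphenyl)ethyl]phenoxy}phenyl)ethyl]benzene-1,2-diol | Oc1cccc(CCc2ccc(Oc3cc(CCc4cccc(O)c4O)ccc3O)cc2)c1 | target

## Step count and risks

Total step count: 8. Longest linear sequence: 7 steps (steps 1, 2, 3, 4, 6, 7 and 8); step 5 is a one-step side branch.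

Step 6 (key step).
- Most likely failure: direct transmetallation of the aryl or vinyl group from boron to palladium, which gives Suzuki-type products instead of the metallate shift. Bromide left from the halogen–lithium exchange favours this by binding the cationic palladium. Incomplete exchange, or protonation of the aryllithium before it reaches boron, would also lower conversion.
- Fallback: Set out from 8 and make the bridge by a Mizoroki–Heck reaction with 3-methoxystyrene (C=Cc1cccc(OC)c1), using Pd(OAc)2, tri(o-tolyl)phosphine and Et3N in DMF at 100 °C. This should give 4-[2-(2,3-dimethoxyphenyl)ethyl]-1-methoxy-2-{4-[(E)-2-(3-methoxyphenyl)ethenyl]phenoxy}benzene F1. Hydrogenation of F1 over Pd/C should then give 15, where the route is rejoined before step 8.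

Step 7.
- Most likely failure: slow C–B cleavage. The carbanion character is stabilised by only one aryl ring, and that ring carries a para-aryloxy donor, so the boronate may persist or be oxidised by adventitious air instead.
- Fallback: Set out from 14 and oxidise the C–B bond with NaOH and H2O2 in THF at 0 °C to racemic 1-{4-[5-(2-(2,3-dimethoxyphenyl)ethyl)-2-methoxyphenoxy]phenyl}-2-(3-methoxyphenyl)ethanol F2. Remove the benzylic hydroxyl by ionic hydrogenation with Et3SiH and trifluoroacetic acid in CH2Cl2; the para-aryloxy group stabilises the benzylic cation that the silane reduces. This returns to the route at 15.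

Step 4.
- Most likely failure: slow aryl transfer to the ortho-methoxy-substituted phenol. Protodeboronation, oxidative homocoupling and hydroxylation of the boronic acid would then consume 7 first.
- Fallback: Set out from 6 and use an Ullmann-type etherification with 1-bromo-4-iodobenzene (CuI, N,N-dimethylglycine, Cs2CO3, dioxane, 90 °C). The C–I bond should react selectively and leave the bromide in place. This gives 8 directly and makes no new compound (F0).

Step 8.
- Most likely failure: incomplete cleavage, in which one of the four methyl ethers survives as a boron chelate on the catechol ring, or oxidation of the freed catechol during aqueous work-up.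
- Fallback: Set out from 15 and switch from electrophilic to nucleophilic dealkylation. Sodium ethanethiolate in DMF at 130 °C attacks the methyl groups by an SN2 reaction under basic, reducing conditions that protect the catechol as its phenoxide. Acidification under inert gas should give 16; no new compound is made (F0).

## Further compounds

F1 | step 6 | 4-[2-(2,3-dimethoxyphenyl)ethyl]-1-methoxy-2-{4-[(E)-2-(3-methoxyphenyl)ethenyl]phenoxy}benzene | COc1cccc(/C=C/c2ccc(Oc3cc(CCc4cccc(OC)c4OC)ccc3OC)cc2)c1
F2 | step 7 | racemic 1-{4-[5-(2-(2,3-dimethoxyphenyl)ethyl)-2-methoxyphenoxy]phenyl}-2-(3-methoxyphenyl)ethanol | COc1cccc(CC(O)c2ccc(Oc3cc(CCc4cccc(OC)c4OC)ccc3OC)cc2)c1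
F0 | step 4 | none | none
F0 | step 8 | none | none
A1 | alternative 1 | 3-[2-(4-methoxy-3-{4-[2-(3-methoxyphenyl)ethyl]phenoxy}phenyl)ethyl]benzene-1,2-diol | Oc1cccc(CCc2ccc(OC)c(Oc3ccc(CCc4cccc(OC)c4)cc3)c2)c1O
A2 | alternative 1 | 2-[2-(2,5-dimethoxytetrahydrofuran-2-yl)-1,3-dioxolan-2-yl]-substituted propyl arene: 2,5-dimethoxy-2-{2-[3-(4-methoxy-3-{4-[2-(3-methoxyphenyl)ethyl]phenoxy}phenyl)propyl]-1,3-dioxolan-2-yl}tetrahydrofuran (mixture of diastereomers) | COC1CCC(OC)(O1)C1(CCCc2ccc(OC)c(Oc3ccc(CCc4cccc(OC)c4)cc3)c2)OCCO1
A3 | alternative 1 | 8-(4-methoxy-3-{4-[2-(3-methoxyphenyl)ethyl]phenoxy}phenyl)-4,5-dioxooctanal | O=CCCC(=O)C(=O)CCCc1ccc(OC)c(Oc2ccc(CCc3cccc(OC)c3)cc2)c1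
A4 | alternative 1 | 1-(furan-2-yl)-4-(4-methoxy-3-{4-[2-(3-methoxyphenyl)ethyl]phenoxy}phenyl)butan-1-one | O=C(CCCc1ccc(OC)c(Oc2ccc(CCc3cccc(OC)c3)cc2)c1)c1ccco1
A5 | alternative 2 | 4-[2-(2,3-dimethoxyphenyl)ethyl]-2-{4-[2-(3-methoxyphenyl)ethyl]phenoxy}phenol | COc1cccc(CCc2ccc(Oc3cc(CCc4cccc(OC)c4OC)ccc3O)cc2)c1
A6 | alternative 2 | 1-{4-[2-(3-methoxyphenyl)ethyl]phenoxy}propan-2-one | CC(=O)COc1ccc(CCc2cccc(OC)c2)cc1
A7 | alternative 2 | 2-[2-(2,3-dimethoxyphenyl)ethyl]-1,3-bis(dimethylamino)trimethinium hexafluorophosphate | CN(C)C=C(CCc1cccc(OC)c1OC)C=[N+](C)C.F[P-](F)(F)(F)(F)F
A8 | alternative 3 | 2-methoxy-6-[2-(4-methoxy-3-{4-[2-(3-methoxyphenyl)ethyl]phenoxy}phenyl)ethyl]phenol | COc1cccc(CCc2ccc(Oc3cc(CCc4cccc(OC)c4O)ccc3OC)cc2)c1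
A9 | alternative 3 | 2-(4-methoxy-3-{4-[2-(3-methoxyphenyl)ethyl]phenoxy}phenyl)ethylmagnesium bromide | COc1cccc(CCc2ccc(Oc3cc(CC[Mg]Br)ccc3OC)cc2)c1
A10 | alternative 3 | 3-fluoroanisole | COc1cccc(F)c1
A11 | alternative 3 | 3-methoxybenzyne | COC1=CC=CC#C1
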